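Readings and results stem from a simulated flask with constants of no real substance; scatter was added.

10.0 is the number I would hold on to. Define the rise time τ as the time at which L stopped climbing on Thursday, read as 8.00 min with the scatter of the readings, and call the count of rise times in a run, t/τ for a run of length t, n. You asked for a quick figure, and your hunch is a ceiling.

| flask | J | E | Q | D | remark | time |
|---|---|---|---|---|---|---|
| Thursday's | 0.20 M | 0.50 M | 71 mM | 15 mM | run made earlier |  |
| alder | 0.20 M | 0.745 M | 71 mM | 15 mM |  | 80 min |
| ash | 0.40 M | 0.745 M | 71 mM | 15 mM |  | 80 min |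
| elm | 0.80 M | 0.745 M | 71 mM | 15 mM |  | 80 min |
| maple | 1.5 M | 0.745 M | 71 mM | 15 mM |  | 80 min |

Thursday's run (percent of the J charged)

| time / min | L / % |
|---|---|
| 2.50 | 1.0 |
| 3.00 | 0.9 |
| 5.00 | 2.9 |
| 8.00 | 5.4 |
| 12.0 | 5.6 |
| 20.0 | 6.4 |
| 30.0 | 5.1 |

(each reading ± 0.5 percentage points)

* [L] at the end for alder, ash, elm, maple, in this order
* how the row runs (rises all the way / hardly changes / falls all the way / falls, then rises / rises, then falls)

- "hardly changes" means that all values lie within two and a half points (for a concentration: within two and a half percent of the largest)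

The forecast, your hunch written down, gives 0.012 M for alder, ash, elm and maple alike, so the row hardly changes; its ground is “a fixed ceiling on L, set by the catalyst rather than by J”.

My reckoning differs. Thursday's flat stretch ends with the last reading at 30.0 min, so it covers 2.75 rise times, while the new flasks run for n = 10.0. Nothing was read beyond that stretch, whose last two readings are 6.4% and 5.1%, each with a scatter of 0.5 percentage points. My bet is that L is fed by a charge that decays pseudo-first-order, halving once per τ, and that L follows it down after the last reading:

share left of such a charge after the run = 0.5^n = 0.0977%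

my estimate of alder's L = Thursday's last reading, 5.1% of 0.20 M, halved 6.25 times = 1.34 × 10⁻⁴ M

That is less than the forecast's figure. It sets aside that alder has 0.745 M of E against Thursday's 0.50 M. For the other flasks I have no run to go on. The samples to watch are the late ones.

The flasks give 2.52 × 10⁻⁴ M, 0.00101 M, 0.00542 M and 0.00365 M for alder, ash, elm and maple: the row rises, then falls, turning near 0.79 M of J.

    J + Q → Q + Z (k = 0.0214 M⁻¹ s⁻¹)
    D + Z ⇌ G (K = 13.0 M⁻¹, k = 0.158 M⁻¹ s⁻¹)
    E + G → D + L (k = 0.0530 M⁻¹ s⁻¹)
    L → X (k = 0.00716 s⁻¹)

In alder the half-life of J by J + Q → Q + Z alone, the other concentrations as charged, is 7.6 min, so the run holds 10.5 half-lives against n = 10.0, and J stands at 0.0680% of its charge; the half-life of L by L → X alone is 1.6 min, shorter than the run, and L stands at 0.126% of the J charged. Maple ran for the same n and its J also stands at 0.0680%, but its L reads 0.243% beside Z at 51.6% of the J charged.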